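**Retrosynthetic overview**

1. The route rests on C4 of the pyranone ring: it carries no hydrogen and is bonded to two arenes (C4a of ring A and C1' of ring B), so it is traced back to the carbonyl carbon of a non-enolisable benzophenone.
2. The C3=C4 bond is cut as an intramolecular Horner–Wadsworth–Emmons olefination of an aryl (diethoxyphosphoryl)acetate tethered through the future O1–C2 ester. This closes the pyranone ring, the only ring made; rings A and B are bought.
3. The O1–C2 ester comes from a 2-hydroxybenzophenone and (diethoxyphosphoryl)acetic acid. The C4–C4a bond comes from Friedel–Crafts acylation of 1,2,3,5-tetramethoxybenzene by O-pivaloyl isovanilloyl chloride, in which AlCl3 also removes the crowded ortho methyl and uncovers the future O1.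
4. The pivalate masks the 3'-OH from the acid chloride stage onward and is removed last by methanolysis.

Key step: step 5

Assumption: isovanillic acid, 1,2,3,5-tetramethoxybenzene and (diethoxyphosphoryl)acetic acid are taken as purchased; the target has no stereocentre, so only regio- and chemoselectivity have to be controlled.

**Step 1**
Reactants: 1 3-hydroxy-4-methoxybenzoic acid (isovanillic acid)
Product: 2 3-(2,2-dimethylpropanoyloxy)-4-methoxybenzoic acid
Conditions: PivCl, aq NaOH, THF, 0 °C; then aq HCl
Reagents that add atoms: pivaloyl chloride (2,2-dimethylpropanoyl chloride), CC(C)(C)C(=O)Cl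
Why: Schotten–Baumann O-acylation, in which the phenoxide of 1 is acylated by pivaloyl chloride in cold aqueous base, any mixed anhydride formed at the carboxylate is hydrolysed in the same medium, and the hindered aryl pivalate should survive the short exposure to cold hydroxide before acidification.

**Step 2**
Reactants: 2 3-(2,2-dimethylpropanoyloxy)-4-methoxybenzoic acid
Product: 3 3-(2,2-dimethylpropanoyloxy)-4-methoxybenzoyl chloride
Conditions: (COCl)2, cat. DMF, CH2Cl2, 0 °C to rt
Reagents that add atoms: oxalyl chloride, O=C(Cl)C(=O)Cl
Why: Acid chloride formation through the Vilsmeier-type chloroiminium from oxalyl chloride and catalytic DMF is mild enough to leave the aryl pivalate and the methyl ether untouched and gives only gaseous by-products, so crude 3 can be used directly.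

**Step 3**
Reactants: 3 3-(2,2-dimethylpropanoyloxy)-4-methoxybenzoyl chloride; 4 1,2,3,5-tetramethoxybenzene
Product: 6 5-(2-hydroxy-3,4,6-trimethoxybenzoyl)-2-methoxyphenyl 2,2-dimethylpropanoate, via tetramethoxybenzophenone 5 (not isolated)
Conditions: AlCl3 (3 equiv), Et2O, 0 °C to rt; then ice-water
Reagents that add atoms: none
Why: Friedel–Crafts acylation at one of the two equivalent C–H positions of 4 (each flanked by two methoxy groups) should give 5, in which AlCl3 chelated to the ketone cleaves the ortho methyl ether that is pushed out of plane by its neighbouring methoxy group (chelation-directed, strain-relieving dealkylation, the usual outcome of AlCl3 acylations of this arene), while the pivalate and the non-chelated methyl ethers are not expected to react in ether at room temperature.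

**Step 4**
Reactants: 6 5-(2-hydroxy-3,4,6-trimethoxybenzoyl)-2-methoxyphenyl 2,2-dimethylpropanoate; 7 (diethoxyphosphoryl)acetic acid
Product: 8 2-[3-(2,2-dimethylpropanoyloxy)-4-methoxybenzoyl]-3,5,6-trimethoxyphenyl (diethoxyphosphoryl)acetate
Conditions: DCC, cat. DMAP, CH2Cl2, 0 °C to rt
Reagents that add atoms: none
Why: Steglich esterification, in which the O-acylisourea of 7 is intercepted by DMAP to give an acylpyridinium reactive enough to acylate the hydrogen-bonded, hindered phenol of 6 under conditions too weakly basic to start the olefination or to touch the pivalate.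

**Step 5**
Reactants: 8 2-[3-(2,2-dimethylpropanoyloxy)-4-methoxybenzoyl]-3,5,6-trimethoxyphenyl (diethoxyphosphoryl)acetate
Product: 9 2-methoxy-5-(5,7,8-trimethoxy-2-oxo-2H-chromen-4-yl)phenyl 2,2-dimethylpropanoate
Conditions: LiCl, DBU, MeCN, 0 °C to rt
Reagents that add atoms: none
Why: LiCl-assisted deprotonation of the only acidic C–H of 8, the P–CH2–C(=O) methylene (the diaryl ketone has no alpha hydrogen), gives a lithium-chelated phosphonate carbanion that adds to the ortho benzophenone carbonyl, and the beta-alkoxyphosphonate collapses through an oxaphosphetane with loss of diethyl phosphate to form the C3=C4 bond. The closest known reaction type is the intramolecular Horner–Wadsworth–Emmons cyclisation of 2-acylaryl phosphonoacetates to coumarins under Masamune–Roush conditions. The pyranone ring closes in a 6-exo-trig mode (carbanion carbon C3 onto the ketone carbon that becomes C4, with the carbonyl oxygen outside the ring), the new alkene is endocyclic and can only be cis, and no stereocentre is formed. The selectivity required is chemoselectivity: addition to the ketone must outrun loss of the aryl ester, either by attack of the base or by expulsion of the phenoxide to a phosphono-ketene. The substrate secures this because the carbanion is held five atoms from a ketone fixed in the ortho position, and the dry, aprotic, non-nucleophilic medium offers no acyl acceptor, so any phenoxide released can only add back. The pivalate and the four methyl ethers should be inert to LiCl/DBU at room temperature.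

**Step 6**
Reactants: 9 2-methoxy-5-(5,7,8-trimethoxy-2-oxo-2H-chromen-4-yl)phenyl 2,2-dimethylpropanoate
Product: 10 3'-hydroxy-5,7,8,4'-tetramethoxy-4-phenylcoumarin [4-(3-hydroxy-4-methoxyphenyl)-5,7,8-trimethoxy-2H-chromen-2-one]
Conditions: K2CO3, MeOH, rt; then aq HCl
Reagents that add atoms: none
Why: Carbonate-promoted methanolysis (transesterification) should cleave the aryl pivalate because the phenoxide is a good leaving group, the methyl ethers are inert, and a lactone opened by methoxide gives a hydroxy-acrylate whose phenol is held cis to the ester and recloses on acidification.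

**Compound list**

1 | 3-hydroxy-4-methoxybenzoic acid (isovanillic acid) | COc1ccc(C(=O)O)cc1O | starting material
2 | 3-(2,2-dimethylpropanoyloxy)-4-methoxybenzoic acid | COc1ccc(C(=O)O)cc1OC(=O)C(C)(C)C | intermediate
3 | 3-(2,2-dimethylpropanoyloxy)-4-methoxybenzoyl chloride | COc1ccc(C(=O)Cl)cc1OC(=O)C(C)(C)C | intermediate
4 | 1,2,3,5-tetramethoxybenzene | COc1cc(OC)c(OC)c(OC)c1 | starting material
5 | 2-methoxy-5-(2,3,4,6-tetramethoxybenzoyl)phenyl 2,2-dimethylpropanoate | COc1ccc(C(=O)c2c(OC)cc(OC)c(OC)c2OC)cc1OC(=O)C(C)(C)C | intermediate
6 | 5-(2-hydroxy-3,4,6-trimethoxybenzoyl)-2-methoxyphenyl 2,2-dimethylpropanoate | COc1ccc(C(=O)c2c(OC)cc(OC)c(OC)c2O)cc1OC(=O)C(C)(C)C | intermediate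
7 | (diethoxyphosphoryl)acetic acid | CCOP(=O)(OCC)CC(=O)O | starting material
8 | 2-[3-(2,2-dimethylpropanoyloxy)-4-methoxybenzoyl]-3,5,6-trimethoxyphenyl (diethoxyphosphoryl)acetate | CCOP(=O)(OCC)CC(=O)Oc1c(OC)c(OC)cc(OC)c1C(=O)c1ccc(OC)c(OC(=O)C(C)(C)C)c1 | intermediate
9 | 2-methoxy-5-(5,7,8-trimethoxy-2-oxo-2H-chromen-4-yl)phenyl 2,2-dimethylpropanoate | COc1ccc(-c2cc(=O)oc3c(OC)c(OC)cc(OC)c23)cc1OC(=O)C(C)(C)C | intermediate
10 | 3'-hydroxy-5,7,8,4'-tetramethoxy-4-phenylcoumarin | COc1ccc(-c2cc(=O)oc3c(OC)c(OC)cc(OC)c23)cc1O | target

**Step count**

Total steps: 6. Longest linear sequence: 6 steps (1 → 2 → 3 → 6 → 8 → 9 → 10; compounds 4 and 7 enter at steps 3 and 4).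

**Steps most likely to fail**

Step 5 (key step). Addition of the carbanion to the ketone, which is flanked by two ortho substituents, may be slower than base-induced loss of the aryl ester, which would return phenol 6. The fallback sets out from 6, replaces steps 4 and 5, and comes back at 9. Heating 6 with ethyl (triphenylphosphoranylidene)acetate in refluxing xylene, with no added base, should exchange the phenol into the ylide ester with loss of ethanol. This gives 2-[3-(2,2-dimethylpropanoyloxy)-4-methoxybenzoyl]-3,5,6-trimethoxyphenyl (triphenylphosphoranylidene)acetate F1. Its neutral ylide carbon closes on the ketone in an intramolecular Wittig reaction with loss of triphenylphosphine oxide, the established thermal route from 2-hydroxybenzophenones to 4-arylcoumarins.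

Step 3. Ether cleavage under AlCl3 may stop short, go to a second methyl group or to the other ortho methoxy, or the pivalate may be lost or migrate. The fallback sets out from 4 and comes back at 6, forming the C4–C4a bond with an organolithium and keeping the pivalate away from AlCl3.
- Lithiation of 4 with n-BuLi/TMEDA in THF at 0 °C, at the C–H flanked by two methoxy groups, should give (2,3,4,6-tetramethoxyphenyl)lithium F2.
- Addition of this to purchased 3-(benzyloxy)-4-methoxybenzaldehyde, with NH4Cl quench, gives racemic [3-(benzyloxy)-4-methoxyphenyl](2,3,4,6-tetramethoxyphenyl)methanol F3.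
- MnO2 in CH2Cl2 oxidises the diaryl carbinol to [3-(benzyloxy)-4-methoxyphenyl](2,3,4,6-tetramethoxyphenyl)methanone F4.
- BCl3 in CH2Cl2 at −78 to 0 °C removes the benzyl group and the ketone-chelated, crowded ortho methyl, giving (2-hydroxy-3,4,6-trimethoxyphenyl)(3-hydroxy-4-methoxyphenyl)methanone F5.
- Pivaloyl chloride/Et3N at 0 °C should acylate only the free ring B phenol, since the ring A phenol is hydrogen-bonded to the ketone and flanked on both sides. This returns 6.

Step 4. Acylation of the hydrogen-bonded, doubly flanked phenol may be slow, so that the activated acid is consumed by rearrangement to the N-acylurea. The fallback sets out from 6 and comes back at 8. The small and much more reactive bromoacetyl bromide (pyridine, CH2Cl2, 0 °C) should give 2-[3-(2,2-dimethylpropanoyloxy)-4-methoxybenzoyl]-3,5,6-trimethoxyphenyl bromoacetate F6. A Michaelis–Arbuzov reaction with triethyl phosphite (neat, 110 °C) then installs the phosphonate with loss of bromoethane.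

**Further compounds**

F1 | step 5 | 2-[3-(2,2-dimethylpropanoyloxy)-4-methoxybenzoyl]-3,5,6-trimethoxyphenyl (triphenylphosphoranylidene)acetate | O=C(C=P(c1ccccc1)(c1ccccc1)c1ccccc1)Oc1c(OC)c(OC)cc(OC)c1C(=O)c1ccc(OC)c(OC(=O)C(C)(C)C)c1
F2 | step 3 | (2,3,4,6-tetramethoxyphenyl)lithium | [Li]c1c(OC)cc(OC)c(OC)c1OC
F3 | step 3 | [3-(benzyloxy)-4-methoxyphenyl](2,3,4,6-tetramethoxyphenyl)methanol (racemic) | COc1ccc(C(O)c2c(OC)cc(OC)c(OC)c2OC)cc1OCc1ccccc1
F4 | step 3 | [3-(benzyloxy)-4-methoxyphenyl](2,3,4,6-tetramethoxyphenyl)methanone | COc1ccc(C(=O)c2c(OC)cc(OC)c(OC)c2OC)cc1OCc1ccccc1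
F5 | step 3 | (2-hydroxy-3,4,6-trimethoxyphenyl)(3-hydroxy-4-methoxyphenyl)methanone | COc1ccc(C(=O)c2c(OC)cc(OC)c(OC)c2O)cc1O
F6 | step 4 | 2-[3-(2,2-dimethylpropanoyloxy)-4-methoxybenzoyl]-3,5,6-trimethoxyphenyl bromoacetate | O=C(CBr)Oc1c(OC)c(OC)cc(OC)c1C(=O)c1ccc(OC)c(OC(=O)C(C)(C)C)c1
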